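**Plan**

- Cuts, in retrosynthetic order: (i) the aryl ester that masks the ring B hydroxyl; (ii) the furan O–C2 bond (cyclodehydration) and C2–C3 bond (Claisen-type acyl transfer), which give back a 3-methylbut-2-enoyl group, a naphthol oxygen and a ring D methylene; (iii) the two ring D bonds from two adjacent ring B carbons to a carbonyl carbon and to that methylene, with the C1–C2 bond of indane-1,3-dione restored.
- Enabling feature: ring D (seven-membered) is an indane-1,3-dione (benzene ring E, both C=O, the CH2) with C2 and C3 of 1,4-naphthoquinone (two adjacent ring B carbons) inserted between one carbonyl carbon and the CH2. That CH2 becomes furan C3, and the quinone oxygen beside it becomes the furan oxygen.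
- Forward order: rings A and B (quinone) and ring E (indanedione) are bought; the key step builds a transient cyclobutane and from it ring D; the furan (ring C) is closed afterwards; the isobutenyl group arrives with the acyl chloride.
- Stereochemistry: the target has no stereocentre and no stereogenic double bond; the four centres of the photoadduct disappear in the same flask.
- Ring letters: A, outer benzene ring of the naphthalene; B, its oxygenated ring; C, furan; D, seven-membered ring; E, benzene ring on D.

Key step: step 2

Remark: the target SMILES shows the hydroxytropone-type tautomer. The final deacylation first delivers the naphthol–ketone form, which differs only in the position of the proton inside the O–H···O=C chelate and is taken to equilibrate at once, so both notations mean one compound.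

**Route**

Step 1
Reactants: 1 indane-1,3-dione
Product: 2 3-oxo-3H-inden-1-yl acetate (3-acetoxy-1H-inden-1-one)
Conditions: AcCl, Et3N, CH2Cl2, −20 °C to 0 °C
Reagents that add atoms: acetyl chloride, CC(=O)Cl
Why: O-acylation of the triethylammonium enolate of the acidic cyclic 1,3-diketone by the acyl chloride (standard enol ester formation), kept cold and free of 4-(dimethylamino)pyridine or cyanide so that neither the O→C acyl shift nor self-condensation of 1 competes.

Step 2
Reactants: 2 3-oxo-3H-inden-1-yl acetate (twofold excess); 3 1,4-naphthoquinone
Product: 7 ring D diketone diol (naphthalene-1,4-diol whose C2 is bonded to one C=O and whose C3 is bonded to the CH2 of a –C(=O)–(1,2-phenylene)–C(=O)–CH2– bridge), via cyclobutane photoadduct 4 (not isolated), via hydroquinone acetate 5 (not isolated), via cyclobutenol 6 (not isolated)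
Conditions: hν (λ > 400 nm), PhH, rt, argon; then K2CO3, MeOH, 0 °C to rt, argon; 1 M HCl
Reagents that add atoms: none
Why: Proposed new method: visible-light excitation of the quinone (n,π* band) gives a triplet that adds, directly or after energy transfer to the indenone, across the C=C bond of the partner through a 1,4-biradical to the cis-fused cyclobutane 4; the closest known reactions are the De Mayo reaction (photocycloaddition of a cyclic 1,3-diketone enol acetate to an alkene, then retro-aldol) and the [2+2] photocycloadditions of 1,4-naphthoquinone to alkenes and enol esters. In methanolic K2CO3 the fast enolisation of the 1,4-diketone should aromatise 4 to hydroquinone 5 before the slower methanolysis of the tertiary acetate gives alkoxide 6, which opens by retro-aldol cleavage of the bond common to the four- and five-membered rings. The cyclobutane is closed by the stepwise [2+2] addition and the seven-membered ring by two-carbon ring expansion of the indanone ring (five to seven), driven by release of the strain of the fused cyclobutene. The four stereocentres of 4 are transient (cis ring fusions from biradical closure) and none remains in 7. The selectivity needed is cleavage of the ring-fusion bond and not of the bond to the former quinone carbon, and it is secured by the prior aromatisation, after which the indanone carbonyl is the only acceptor for the retro-aldol; addition at C=C and not at C=O (oxetane) is favoured by the conjugated, electron-poor enol ester double bond and long-wavelength light, and the symmetry of both partners removes any regiochemical question.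

Step 3
Reactants: 7 ring D diketone diol; 8 3-methylbut-2-enoyl chloride (two equivalents are consumed, one per naphthol oxygen; 2.5 equiv charged)
Product: 9 bis(3-methylbut-2-enoate) of 7
Conditions: 8 (2.5 equiv), pyridine, 4-(dimethylamino)pyridine (cat.), CH2Cl2, 0 °C to rt, argon
Reagents that add atoms: 3-methylbut-2-enoyl chloride (the second equivalent of 8), CC(C)=CC(=O)Cl
Why: Nucleophile-catalysed O-acylation of both phenols by the acid chloride (pyridine/4-(dimethylamino)pyridine esterification), each hydroxyl taking up one acyl group; the excess of reagent carries the hydrogen-bonded hydroxyl next to the ketone, and the weak base keeps vinylketene formation and loss of conjugation low.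

Step 4
Reactants: 9 bis(3-methylbut-2-enoate) of 7
Product: 11 radermachol 3-methylbut-2-enoate (furan closed; ring B hydroxyl still acylated), via triketone naphthol 10 (not isolated)
Conditions: K2CO3, DMF, 50 °C; 1 M HCl; then 4-MeC6H4SO3H·H2O (cat.), PhMe, reflux
Reagents that add atoms: none
Why: Baker–Venkataraman-type intramolecular Claisen O→C acyl transfer (5-exo attack of the benzylic ketone enolate on the neighbouring aryl ester) should give the 2-(hydroxyaryl) 1,3-diketone 10, whose naphthol oxygen then adds to the side-chain ketone and loses water under acid to the aromatic furan (cyclodehydration of an α-(2-hydroxyaryl) ketone), the ring ketone being unable to take this role because its carbon is held in ring D.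

Step 5
Reactants: 11 radermachol 3-methylbut-2-enoate
Product: 12 radermachol
Conditions: K2CO3, MeOH, rt; 1 M HCl
Reagents that add atoms: none
Why: Methoxide transesterification of the activated aryl ester beside the ketone should free the hydroxyl as the chelated vinylogous acid, while furan, isobutenyl group and ketones are inert to carbonate at room temperature.

**Compound list**

1 | indane-1,3-dione | O=C1CC(=O)c2ccccc12 | starting material
2 | 3-oxo-3H-inden-1-yl acetate (3-acetoxy-1H-inden-1-one) | CC(=O)OC1=CC(=O)c2ccccc12 | intermediate
3 | 1,4-naphthoquinone | O=C1C=CC(=O)c2ccccc12 | starting material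
4 | cyclobutane photoadduct, not isolated, racemic, cis-anti-cis (relative configuration drawn): cyclobutane made of C2 and C3 of a 2,3-dihydro-1,4-naphthoquinone and C2 and C3 of an indan-1-one; indanone C3 bears OAc; OAc and the indanone C2–H lie on the cyclobutane face that carries the naphthalenedione ring | CC(=O)O[C@]12c3ccccc3C(=O)[C@H]1[C@H]1[C@@H]2C(=O)c2ccccc2C1=O | intermediate
5 | hydroquinone acetate, not isolated, racemic, cis ring fusion: tautomer of 4 in which the dione ring is a naphthalene-1,4-diol, so that the four-membered ring is a cyclobutene fused to the naphthalene | CC(=O)O[C@]12c3ccccc3C(=O)[C@H]1c1c2c(O)c2ccccc2c1O | intermediate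
6 | cyclobutenol, not isolated, racemic: 5 with OH in place of OAc (reacts on as its alkoxide) | O[C@]12c3ccccc3C(=O)[C@H]1c1c2c(O)c2ccccc2c1O | intermediate
7 | ring D diketone diol: naphthalene-1,4-diol with C2 bonded to one C=O and C3 to the CH2 of a –C(=O)–(1,2-phenylene)–C(=O)–CH2– bridge | O=C1Cc2c(O)c3ccccc3c(O)c2C(=O)c2ccccc12 | intermediate
8 | 3-methylbut-2-enoyl chloride | CC(C)=CC(=O)Cl | starting material
9 | bis(3-methylbut-2-enoate) of 7 (both naphthol oxygens acylated) | CC(C)=CC(=O)Oc1c2CC(=O)c3ccccc3C(=O)c2c(OC(=O)C=C(C)C)c2ccccc12 | intermediate
10 | triketone naphthol, not isolated, racemic and labile at the acylated ring D carbon (one enantiomer drawn): the ring D CH bears the 3-methylbut-2-enoyl group, the neighbouring ring B oxygen is a free OH, the other ring B oxygen is still esterified | CC(C)=CC(=O)[C@H]1C(=O)c2ccccc2C(=O)c2c(OC(=O)C=C(C)C)c3ccccc3c(O)c12 | intermediate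
11 | radermachol 3-methylbut-2-enoate: 12 in its naphthol form with that hydroxyl acylated | CC(C)=Cc1oc2c3ccccc3c(OC(=O)C=C(C)C)c3c2c1C(=O)c1ccccc1C3=O | intermediate
12 | radermachol | CC(C)=Cc1oc2c3c(c(O)c4ccccc4c(=O)c13)C(=O)c1ccccc1-2 | target

**Step count and risks**

Total steps: 5. Longest linear sequence: 5 steps (1 → 2 → 7 → 9 → 11 → 12).

Steps most likely to fail:

1. Step 2. What may go wrong: triplet energy may be spent on homodimerisation of the indenone or the quinone, or on addition at a quinone carbonyl. In the base stage, loss of the acetate ahead of aromatisation would open a fragmentation toward the quinone carbonyl, with no ring expansion. Fallback with known chemistry, forming the same two bonds in the ground state by aryne insertion into the C1–C2 bond of a 1,3-dicarbonyl compound (acyl-alkylation of an aryne). It sets out from 1: the lithium enolate of 1 and purchased 2-bromo-1,4-dimethoxynaphthalene F1 are treated with lithium 2,2,6,6-tetramethylpiperidide in THF (−78 °C to rt). Dehydrobromination gives 1,4-dimethoxy-2,3-didehydronaphthalene F2, which takes up the enolate carbon, closes onto the neighbouring carbonyl and fragments, to give the dimethyl ether of 7 F3. BBr3 in CH2Cl2 (−78 °C to rt) then frees both hydroxyls and the route is rejoined at 7.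

2. Step 4. What may go wrong: the O→C acyl shift may be outrun by loss or intermolecular exchange of the acyl group between naphtholate oxygens, and under acid the diketone enol may add to the enone double bond instead of the naphthol closing the furan. Fallback by intermolecular C-acylation on a protected diol, setting out from 7: MOMCl and i-Pr2NEt in CH2Cl2 give the bis(methoxymethyl) ether of 7 F4. Its lithium enolate (LiN(SiMe3)2, two equivalents, THF, −78 °C) is C-acylated by 8 to the 2-acyl 1,3-diketone F5. HCl in MeOH (50 °C) removes both acetals, and the freed naphthol beside the diketone cyclodehydrates, so that the route is rejoined at 12 and steps 3 to 5 are replaced.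

3. Step 1. What may go wrong: C-acylation or base-induced self-condensation of 1 during acetylation, and hydrolysis of the anhydride-like enol ester during isolation. Fallback by vinylogous acyl substitution, setting out from 1: (COCl)2 with catalytic N,N-dimethylformamide in CH2Cl2 gives 3-chloro-1H-inden-1-one F6. AgOAc in dry MeCN replaces chloride by acetate through addition–elimination at the β-carbon, and the filtered solution rejoins the route at 2.

**Further compounds**

F1 | step 2 | 2-bromo-1,4-dimethoxynaphthalene | COc1cc(Br)c(OC)c2ccccc12
F2 | step 2 | 1,4-dimethoxy-2,3-didehydronaphthalene | COC1=C2C=CC=CC2=C(OC)C#C1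
F3 | step 2 | dimethyl ether of 7 | COc1c2CC(=O)c3ccccc3C(=O)c2c(OC)c2ccccc12
F4 | step 4 | bis(methoxymethyl) ether of 7 | COCOc1c2CC(=O)c3ccccc3C(=O)c2c(OCOC)c2ccccc12
F5 | step 4 | 2-acyl 1,3-diketone (F4 with the 3-methylbut-2-enoyl group on the ring D CH, racemic, one enantiomer drawn) | COCOc1c2[C@H](C(=O)C=C(C)C)C(=O)c3ccccc3C(=O)c2c(OCOC)c2ccccc12
F6 | step 1 | 3-chloro-1H-inden-1-one | ClC1=CC(=O)c2ccccc12
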